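Abbreviations: MOM = methoxymethyl, Tf = trifluoromethanesulfonyl, pin = pinacolato, HMDS = hexamethyldisilazane, TMEDA = N,N,N',N'-tetramethylethylenediamine, dppf = 1,1'-bis(diphenylphosphino)ferrocene.

## Analysis of the target

The target 22 is a flavone: a benzo ring A fused to a 4-pyranone ring C, with aryl ring B on C2. It has no stereocenter. Ring A is hexasubstituted: C4a carries the C4 carbonyl, C8a carries O1, and C5 to C8 carry OH, OMe, OH and OMe in turn. Ring B is a methoxyhydroquinone (OMe at C2', OH at C3' and C6') joined to C2 through a carbon with two ortho substituents. The sensitive groups are the ring B hydroquinone, which air oxidises to the quinone under base, and the pyranone, which hydroxide can open at C2. The synthesis is hard because ring A has no hydrogen, so closures of ring C that substitute a ring A C–H bond are not available, and four oxygens of two kinds must be placed without ambiguity. The strategy rests on C4a and C8a being neighbours and on the alternation of the C5 to C8 oxygens: a benzene ring with SiMe3 on the future C4a, a triflate on each neighbour and OMe, OMOM, OMe on the other three carbons (compound 10) is mirror-symmetric through the silicon-bearing carbon and C7. Whichever triflate leaves, the same aryne forms, and the triflate that stays is the masked C5 hydroxyl.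

## Retrosynthetic reasoning

Unmasking. Target 22 is taken back to the tris-MOM ether 21 by cutting three acetal C–O bonds, and 21 to the C5 triflate 20 by cutting one S–O bond. This order keeps the hydroquinone of ring B and the C7 phenol masked until a last, acidic step in which a hydroquinone is safe; the only basic operation is then run on a fully protected compound. The C5 oxygen needs no protecting group of its own, because it is the sulfonate that the ring-forming step leaves behind.

Ring C. Compound 20 is cut at C8a–O1, C4a–C4 and O1–C2, which gives the aryne 18 and the arylpropiolic acid 17; 18 comes from the silyl bis-triflate 10. The cut is made here because ring A cannot be acylated at a C–H bond, whereas an aryne lets the oxygen and the acyl carbon be added to two neighbouring ring carbons in one event. Cuts at C2–C1' or C3–C4 would leave the attachment of carbon and oxygen to the hydrogen-free ring unsolved. In the forward direction the carboxylate oxygen has to add to the aryne carbon away from the triflate, the acyl group has to shift to the neighbouring carbon to give the phenoxide 19, and 19 has to close onto the alkyne.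

Aryne precursor. Compound 10 is cut at its two O–S bonds to the silyl resorcinol 9, and 9 at its C–Si bond to the bromoresorcinol 6, through the bis(silyl ether) 7 and the phenoxide 8. Silicon can reach a fully substituted ring carbon only through a carbanion, and a bromine–lithium exchange followed by an O-to-C silyl shift does this without an external silicon electrophile. The symmetry of 6 means that it does not matter which oxygen gives up its silyl group.

Ring A oxygens. Compound 6 is cut at C–Br to the resorcinol 5; 5 is cut at its two new C–O bonds to the dibromide 3 through the bis(boronate) 4; and 3 goes back through the MOM ether 2 to syringol 1. The three contiguous oxygens of 1 become the C6, C7 and C8 oxygens. The innate selectivity of electrophilic bromination marks first the two carbons that need oxygen and then the carbon that needs silicon.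

Ring B acid. Acid 17 is cut at the carboxyl C–C bond to the lithium acetylide 16, which comes from the dibromoalkene 15; 15 is cut at C=C to the aldehyde 14; 14 is cut at the formyl C–C bond to the aryllithium 13, which comes from the bis-MOM ether 12 of methoxyhydroquinone 11. The ring hydrogen between the methoxy group and one MOM ether is the most acidic, so directed metalation places the carbon on the correct position of ring B.

## Alternatives that were turned down

Alternative 1: Ring A would be built at C8–C8a from a four-carbon squaric unit fused onto a preformed 2-aryl-4-pyranone. A pyranone metalated next to its carbonyl would add to the mixed squarate A3 to give the hydroxycyclobutenone A2. Heating A2 would open the four-membered ring to a dienylketene, which closes in a six-electron electrocyclisation onto the pyranone C–H beside the ring oxygen; tautomerisation gives the 5,8-hydroquinone A1. Methylation of the unchelated C8 hydroxyl and acid removal of the tert-butyl and MOM groups would finish.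
- For: every oxygen of ring A is fixed by the connectivity of A3, and C5–OH and C8–OH differ by chelation. The ring closure has no counterpart to the direction of addition across an aryne, and on that point it is the stronger plan.
- Against: a 4-pyranone metalated beside the carbonyl is hard to make, because the ring is a vinylogous ester that accepts nucleophiles at C2 and C6. Attack on A3 must choose the carbonyl next to the methoxy carbon, and only size separates the two; the wrong choice exchanges the C6 and C7 substituents. The dienylketene can be trapped by its own tertiary hydroxyl as a butenolide. A1 is an electron-rich hydroquinone that air converts to the quinone before it can be methylated. The pyranone also needs its own synthesis, so the route is no shorter.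
- Comparison: the chosen strategy uses two simple benzenoid precursors and concentrates its uncertainty in one step.

Alternative 2: The cut is at C4a–C4 and O1–C2. The resorcinol A5, whose single ring hydrogen is the future C4a, would be heated without solvent with the keto ester A6. C-acylation and cyclodehydration of the resulting diketone onto a neighbouring hydroxyl give A4 with the 5-hydroxyl already free, and one hydrogenolysis removes the three benzyl groups.
- For: this is the shortest plan. A5 is a benzyl analogue of compound 5 and needs no halogen, silicon or sulfonate. Its symmetry removes every regiochemical question. On step count and on regiochemical safety it is stronger than the chosen route.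
- Against: thermal annulations of this kind need temperatures near 250 °C. The ketone of A6 is twisted and shielded by two ortho substituents, so closure of O1–C2 by attack of a phenol on that carbonyl is slow, and condensation of the ring carbon with the ketone leads toward a 4-arylcoumarin. Benzyl aryl ethers on electron-rich rings migrate or cleave at such temperatures, and A5 is easily oxidised.
- Comparison: the chosen strategy forms both bonds to ring A at 125 °C by a mechanism that does not depend on the nucleophilicity of a ring carbon. It closes ring C by intramolecular attack of a phenoxide on an alkyne carbon, not by condensation at a hindered ketone, and has no coumarin pathway.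

Alternative 3: The cut is at C8a–O1. The diketone A8, with a 2,6-dibromoaryl ketone as ring A, would be cyclised with a monovalent copper catalyst, a phenanthroline-type ligand and a carbonate base. The enolate oxygen displaces one of the two equivalent ortho bromines and gives the 5-bromoflavone A7. The remaining bromine must then be converted into the hydroxyl, and the benzyl and MOM groups removed.
- For: the dibromide is symmetric, so there is no regiochemistry, and intramolecular O-arylation of ortho-haloaryl diketones is dependable. In reliability of the ring closure it is probably stronger than the chosen key step.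
- Against: A8 joins two aroyl groups that each have two ortho substituents, and the Claisen-type acylation that would make it is severely hindered. Such a diketone is open to retro-Claisen cleavage under carbonate at the temperature of copper catalysis. The leftover C5–Br lies between the peri carbonyl and the C6 methoxy group, so its conversion to C5–OH needs a second metal-catalysed C–O formation at a doubly flanked carbon, with hydrodebromination as the easy side path and hot hydroxide threatening the pyranone.
- Comparison: the chosen strategy brings the C5 oxygen in from the start as the sulfonate that survives the aryne step and unmasks it by S–O cleavage at room temperature; the step counts are similar.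

Key step: step 11

Remark on the chemistry: rotation about the C2–C1' bond is assumed to be fast at room temperature, so the target is treated as achiral. The C7 oxygen is carried as a MOM ether so that all three acetals fall together in the last step.

## Route

Step 1
Reactants: 1 2,6-dimethoxyphenol (syringol)
Product: 2 1,3-dimethoxy-2-(methoxymethoxy)benzene
Conditions: MOMCl, i-Pr2NEt, CH2Cl2, 0 °C to rt
Reagents that add atoms: chloromethyl methyl ether (MOMCl), COCCl
Why: Williamson-type O-alkylation of the phenol by the reactive α-chloro ether. The acetal tolerates the organometallic, basic and fluoride steps ahead and is removed by acid at the end.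

Step 2
Reactants: 2 1,3-dimethoxy-2-(methoxymethoxy)benzene
Product: 3 1,5-dibromo-2,4-dimethoxy-3-(methoxymethoxy)benzene
Conditions: NBS (2 equiv), MeCN, 0 °C to rt
Reagents that add atoms: N-bromosuccinimide (NBS), O=C1CCC(=O)N1Br
Why: Electrophilic aromatic bromination. Each bromine enters para to one methoxy group and ortho to the other; the position para to the twisted central acetal oxygen is meta to both methoxy groups and is the least activated, as in the dibromination of 1,2,3-trialkoxybenzenes.

Step 3
Reactants: 3 1,5-dibromo-2,4-dimethoxy-3-(methoxymethoxy)benzene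
Product: 5 4,6-dimethoxy-5-(methoxymethoxy)benzene-1,3-diol, via bis(pinacolboronate) 4 (not isolated)
Conditions: B2pin2, PdCl2(dppf), KOAc, 1,4-dioxane, 90 °C; then H2O2, aq. NaOH, THF, 0 °C; buffer to pH 6
Reagents that add atoms: hydrogen peroxide, OO; bis(pinacolato)diboron, CC1(C)OB(OC1(C)C)B1OC(C)(C)C(C)(C)O1 (its boron is present only in 4)
Why: Double Miyaura borylation (oxidative addition of zerovalent palladium into each C–Br bond, acetate-assisted transmetalation with the diboron), then the standard peroxide oxidation of aryl boronates, in which the aryl group migrates from boron to oxygen at the same carbon. Each C–Br bond has only one ortho substituent, so both couplings should proceed.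

Step 4
Reactants: 5 4,6-dimethoxy-5-(methoxymethoxy)benzene-1,3-diol
Product: 6 2-bromo-4,6-dimethoxy-5-(methoxymethoxy)benzene-1,3-diol
Conditions: NBS (1 equiv), CH2Cl2, −78 to −20 °C
Reagents that add atoms: N-bromosuccinimide (NBS), O=C1CCC(=O)N1Br
Why: Electrophilic aromatic bromination at the only ring hydrogen, which lies between the two hydroxyls and is the most nucleophilic site. Low temperature and one equivalent of reagent are meant to limit oxidation of the electron-rich ring.

Step 5
Reactants: 6 2-bromo-4,6-dimethoxy-5-(methoxymethoxy)benzene-1,3-diol
Product: 9 4,6-dimethoxy-5-(methoxymethoxy)-2-(trimethylsilyl)benzene-1,3-diol, via bis(trimethylsilyl) ether 7 (not isolated), via lithium phenoxide 8 (not isolated)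
Conditions: HMDS, THF, 65 °C, then evaporate; n-BuLi, THF, −78 °C to rt; MeOH, K2CO3 (cat.), 0 °C; pH 7 buffer
Reagents that add atoms: hexamethyldisilazane (HMDS), C[Si](C)(C)N[Si](C)(C)C
Why: O-silylation, bromine–lithium exchange and retro-Brook rearrangement: the aryllithium between two silyloxy groups takes a silyl group from oxygen to carbon in a 1,3-shift driven by formation of the phenoxide, the standard entry to ortho-silyl phenols. The remaining labile aryl silyl ether is removed by buffered methanolysis without acid, so that the electron-rich C–Si bond is not protonated.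

Step 6
Reactants: 9 4,6-dimethoxy-5-(methoxymethoxy)-2-(trimethylsilyl)benzene-1,3-diol
Product: 10 4,6-dimethoxy-5-(methoxymethoxy)-2-(trimethylsilyl)-1,3-phenylene bis(trifluoromethanesulfonate)
Conditions: Tf2O, pyridine, CH2Cl2, −20 to 0 °C
Reagents that add atoms: trifluoromethanesulfonic anhydride (Tf2O), O=S(=O)(OS(=O)(=O)C(F)(F)F)C(F)(F)F
Why: O-sulfonylation of both phenols. The small, very reactive anhydride can reach hydroxyls flanked by SiMe3 and OMe, and the pyridine buffer protects the arylsilane from protodesilylation.

Step 7
Reactants: 11 2-methoxybenzene-1,4-diol (methoxyhydroquinone)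
Product: 12 2-methoxy-1,4-bis(methoxymethoxy)benzene
Conditions: MOMCl, i-Pr2NEt, CH2Cl2, 0 °C to rt, argon
Reagents that add atoms: chloromethyl methyl ether (MOMCl), COCCl
Why: Williamson-type O-alkylation of both phenols. The MOM groups mask the air-sensitive hydroquinone and later serve as directing groups for metalation.

Step 8
Reactants: 12 2-methoxy-1,4-bis(methoxymethoxy)benzene
Product: 14 2-methoxy-3,6-bis(methoxymethoxy)benzaldehyde, via aryllithium 13 (not isolated)
Conditions: n-BuLi, TMEDA, THF, −78 to 0 °C; DMF, −78 °C to rt; H2O
Reagents that add atoms: N,N-dimethylformamide (DMF), CN(C)C=O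
Why: Directed ortho-metalation followed by formylation of the aryllithium. The hydrogen between the methoxy group and a MOM ether has two coordinating, acidifying oxygen neighbours and should be removed in preference to the two hydrogens that have only one.

Step 9
Reactants: 14 2-methoxy-3,6-bis(methoxymethoxy)benzaldehyde
Product: 15 2-(2,2-dibromoethenyl)-3-methoxy-1,4-bis(methoxymethoxy)benzene
Conditions: CBr4, PPh3, Zn, CH2Cl2, 0 °C to rt
Reagents that add atoms: carbon tetrabromide, BrC(Br)(Br)Br
Why: First stage of the Corey–Fuchs sequence, a Wittig reaction of the ylide Ph3P=CBr2 with the aldehyde. Zinc dust forms the ylide without excess phosphine and keeps the medium free of acid that would threaten the acetals.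

Step 10
Reactants: 15 2-(2,2-dibromoethenyl)-3-methoxy-1,4-bis(methoxymethoxy)benzene
Product: 17 3-[2-methoxy-3,6-bis(methoxymethoxy)phenyl]prop-2-ynoic acid, via lithium acetylide 16 (not isolated)
Conditions: n-BuLi (2.2 equiv), THF, −78 °C; CO2, −78 to 0 °C; cold dilute HCl to pH 3
Reagents that add atoms: carbon dioxide, O=C=O
Why: Second stage of the Corey–Fuchs sequence (bromine–lithium exchange, Fritsch–Buttenberg–Wiechell shift to the alkyne, deprotonation), then carboxylation of the lithium acetylide. The brief, cold acidification should leave the aryl MOM ethers intact.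

Step 11
Reactants: 10 4,6-dimethoxy-5-(methoxymethoxy)-2-(trimethylsilyl)-1,3-phenylene bis(trifluoromethanesulfonate); 17 3-[2-methoxy-3,6-bis(methoxymethoxy)phenyl]prop-2-ynoic acid
Product: 20 6,8-dimethoxy-7-(methoxymethoxy)-2-[2-methoxy-3,6-bis(methoxymethoxy)phenyl]-4-oxo-4H-chromen-5-yl trifluoromethanesulfonate, via triflyloxyaryne 18 (not isolated), via cesium ynone phenoxide 19 (not isolated)
Conditions: CsF (excess), THF, 125 °C, sealed tube
Reagents that add atoms: none
Why: Fluoride attacks the silicon of 10 and either of the two equivalent triflates leaves, so only aryne 18 can form, while excess CsF holds acid 17 as its cesium carboxylate. The carboxylate oxygen should add to the aryne carbon beside the methoxy group and away from the remaining triflate, because the strongly σ-withdrawing, bulky triflate polarises the triple bond more than the methoxy group on the other flank and places the negative charge on the carbon next to itself. That aryl anion attacks the ester carbonyl through a four-membered transition state, and opening of the tetrahedral intermediate gives the ortho-acyl phenoxide 19, which forms C8a–O1 and C4a–C4. The closest known reaction type is the insertion of arynes into the C–O bond of carboxylic acids to give ortho-hydroxyaryl ketones, which with arylpropiolic acids leads on to flavones. Ring C then closes by 6-endo-dig oxa-Michael addition of the C8a phenoxide to the β-carbon of the ynone (O1–C2); the conjugate mode is favoured over 5-exo attack at the α-carbon, and the resulting vinyl anion takes up the proton that the acid supplied. No stereocenter is formed. The step needs regioselectivity across the aryne, which the triflate is relied on to provide against the weaker opposing pull of the methoxy group. It also needs the aryl anion to undergo the intramolecular acyl shift faster than loss of the neighbouring triflate or protonation, for which the aprotic medium and the proximity of the ester carbonyl are relied on.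

Step 12
Reactants: 20 6,8-dimethoxy-7-(methoxymethoxy)-2-[2-methoxy-3,6-bis(methoxymethoxy)phenyl]-4-oxo-4H-chromen-5-yl trifluoromethanesulfonate
Product: 21 5-hydroxy-6,8-dimethoxy-7-(methoxymethoxy)-2-[2-methoxy-3,6-bis(methoxymethoxy)phenyl]-4H-chromen-4-one
Conditions: Et4NOH (aq.), 1,4-dioxane, rt
Reagents that add atoms: none
Why: Hydroxide attacks the sulfonyl sulfur of the aryl triflate and releases the phenoxide (S–O cleavage), a standard mild unmasking of aryl triflates. The two ortho substituents of ring B shield C2 from conjugate attack, and the hydroquinone is still protected while base is present.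

Step 13
Reactants: 21 5-hydroxy-6,8-dimethoxy-7-(methoxymethoxy)-2-[2-methoxy-3,6-bis(methoxymethoxy)phenyl]-4H-chromen-4-one
Product: 22 2-(3,6-dihydroxy-2-methoxyphenyl)-5,7-dihydroxy-6,8-dimethoxy-4H-chromen-4-one (5,7,3',6'-tetrahydroxy-6,8,2'-trimethoxyflavone)
Conditions: HCl (aq.), MeOH, 50 °C, argon
Reagents that add atoms: none
Why: Acid-catalysed acetal exchange with methanol removes the three MOM groups. The aryl methyl ethers, the chromone and the free hydroquinone are stable to dilute acid.

## Compound list

1 | 2,6-dimethoxyphenol (syringol) | COc1cccc(OC)c1O | starting material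
2 | 1,3-dimethoxy-2-(methoxymethoxy)benzene | COCOc1c(OC)cccc1OC | intermediate
3 | 1,5-dibromo-2,4-dimethoxy-3-(methoxymethoxy)benzene | COCOc1c(OC)c(Br)cc(Br)c1OC | intermediate
4 | 2,2'-[4,6-dimethoxy-5-(methoxymethoxy)-1,3-phenylene]bis(4,4,5,5-tetramethyl-1,3,2-dioxaborolane) | COCOc1c(OC)c(B2OC(C)(C)C(C)(C)O2)cc(B2OC(C)(C)C(C)(C)O2)c1OC | intermediate (not isolated)
5 | 4,6-dimethoxy-5-(methoxymethoxy)benzene-1,3-diol | COCOc1c(OC)c(O)cc(O)c1OC | intermediate
6 | 2-bromo-4,6-dimethoxy-5-(methoxymethoxy)benzene-1,3-diol | COCOc1c(OC)c(O)c(Br)c(O)c1OC | intermediate
7 | [2-bromo-4,6-dimethoxy-5-(methoxymethoxy)-1,3-phenylene]bis(oxy)bis(trimethylsilane) | COCOc1c(OC)c(O[Si](C)(C)C)c(Br)c(O[Si](C)(C)C)c1OC | intermediate (not isolated)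
8 | lithium 4,6-dimethoxy-5-(methoxymethoxy)-2-(trimethylsilyl)-3-[(trimethylsilyl)oxy]phenolate | COCOc1c(OC)c([O-])c([Si](C)(C)C)c(O[Si](C)(C)C)c1OC.[Li+] | intermediate (not isolated)
9 | 4,6-dimethoxy-5-(methoxymethoxy)-2-(trimethylsilyl)benzene-1,3-diol | COCOc1c(OC)c(O)c([Si](C)(C)C)c(O)c1OC | intermediate
10 | 4,6-dimethoxy-5-(methoxymethoxy)-2-(trimethylsilyl)-1,3-phenylene bis(trifluoromethanesulfonate) | COCOc1c(OC)c(OS(=O)(=O)C(F)(F)F)c([Si](C)(C)C)c(OS(=O)(=O)C(F)(F)F)c1OC | intermediate
11 | 2-methoxybenzene-1,4-diol (methoxyhydroquinone) | COc1cc(O)ccc1O | starting material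
12 | 2-methoxy-1,4-bis(methoxymethoxy)benzene | COCOc1ccc(OCOC)c(OC)c1 | intermediate
13 | [2-methoxy-3,6-bis(methoxymethoxy)phenyl]lithium | [Li]c1c(OC)c(OCOC)ccc1OCOC | intermediate (not isolated)
14 | 2-methoxy-3,6-bis(methoxymethoxy)benzaldehyde | COCOc1ccc(OCOC)c(OC)c1C=O | intermediate
15 | 2-(2,2-dibromoethenyl)-3-methoxy-1,4-bis(methoxymethoxy)benzene | COCOc1ccc(OCOC)c(OC)c1C=C(Br)Br | intermediate
16 | lithium [2-methoxy-3,6-bis(methoxymethoxy)phenyl]ethynide | COCOc1ccc(OCOC)c(OC)c1C#C[Li] | intermediate (not isolated)
17 | 3-[2-methoxy-3,6-bis(methoxymethoxy)phenyl]prop-2-ynoic acid | COCOc1ccc(OCOC)c(OC)c1C#CC(=O)O | intermediate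
18 | 2,4-dimethoxy-3-(methoxymethoxy)-5,6-didehydrophenyl trifluoromethanesulfonate (3-triflyloxyaryne) | COCOC1=C(OC)C#CC(OS(=O)(=O)C(F)(F)F)=C1OC | intermediate (not isolated)
19 | cesium 4,6-dimethoxy-5-(methoxymethoxy)-2-{3-[2-methoxy-3,6-bis(methoxymethoxy)phenyl]prop-2-ynoyl}-3-[(trifluoromethanesulfonyl)oxy]phenolate | COCOc1ccc(OCOC)c(OC)c1C#CC(=O)c1c([O-])c(OC)c(OCOC)c(OC)c1OS(=O)(=O)C(F)(F)F.[Cs+] | intermediate (not isolated)
20 | 6,8-dimethoxy-7-(methoxymethoxy)-2-[2-methoxy-3,6-bis(methoxymethoxy)phenyl]-4-oxo-4H-chromen-5-yl trifluoromethanesulfonate | COCOc1ccc(OCOC)c(OC)c1-c1cc(=O)c2c(OS(=O)(=O)C(F)(F)F)c(OC)c(OCOC)c(OC)c2o1 | intermediate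
21 | 5-hydroxy-6,8-dimethoxy-7-(methoxymethoxy)-2-[2-methoxy-3,6-bis(methoxymethoxy)phenyl]-4H-chromen-4-one | COCOc1ccc(OCOC)c(OC)c1-c1cc(=O)c2c(O)c(OC)c(OCOC)c(OC)c2o1 | intermediate
22 | 2-(3,6-dihydroxy-2-methoxyphenyl)-5,7-dihydroxy-6,8-dimethoxy-4H-chromen-4-one | COc1c(O)ccc(O)c1-c1cc(=O)c2c(O)c(OC)c(O)c(OC)c2o1 | target

## Step count and least certain steps

Total: 13 steps. Longest linear sequence: 9 steps (steps 1 to 6, then 11 to 13); the ring B branch is 4 steps (steps 7 to 10).

Step 11 (key step). Four processes can divert it.
- The carboxylate may add at the aryne carbon beside the triflate, because the methoxy group on the other flank directs the opposite way and only the difference between the two substituents decides.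
- The aryl anion may lose the neighbouring triflate (a second aryne) or take the sulfonyl group from oxygen to carbon before the acyl shift.
- The aryl anion may be protonated by bifluoride, which stops the sequence at an aryl ester.
- The propiolate may lose carbon dioxide at 125 °C.

The fallback gives up the aryne and joins the rings by acylation of an aryllithium. It sets out from 6 and 17 and comes back at the target 22. Both hydroxyls of 6 are protected (MOMCl, i-Pr2NEt) to give 2-bromo-4,6-dimethoxy-1,3,5-tris(methoxymethoxy)benzene F1. Acid 17 is coupled with MeNHOMe·HCl (carbodiimide, i-Pr2NEt) to the Weinreb amide N-methoxy-3-[2-methoxy-3,6-bis(methoxymethoxy)phenyl]-N-methylprop-2-ynamide F2. Bromine–lithium exchange on F1 (n-BuLi, THF, −78 °C) and acylation of the aryllithium with F2 should give the ynone 1-[3,5-dimethoxy-2,4,6-tris(methoxymethoxy)phenyl]-3-[2-methoxy-3,6-bis(methoxymethoxy)phenyl]prop-2-yn-1-one F3. HCl in methanol removes the five acetals to give 3-(3,6-dihydroxy-2-methoxyphenyl)-1-(2,4,6-trihydroxy-3,5-dimethoxyphenyl)prop-2-yn-1-one F4. Either ortho hydroxyl of F4 closes ring C by conjugate addition (catalytic Et2NH, EtOH, argon), and because ring A is symmetric both give 22.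

Step 3. The second borylation may stop short, the electron-rich boronate may lose boron to a proton, and alkaline peroxide may over-oxidise the resorcinol to a quinone. The fallback replaces the boron detour by direct palladium-catalysed hydroxylation of both C–Br bonds (Pd2(dba)3, t-BuXPhos, KOH, 1,4-dioxane/H2O, 100 °C). It sets out from 3 and comes back at 5, with no new compound.

Step 4. The N-bromo reagent may oxidise the para-methoxyphenol to a quinone instead of substituting the ring. The fallback installs silicon by directed metalation without any halogen; it sets out from 5 and comes back at 9. Carbamoylation (Et2NCOCl, NaH, THF) gives 4,6-dimethoxy-5-(methoxymethoxy)-1,3-phenylene bis(diethylcarbamate) F5. Lithiation at the only ring hydrogen, between the two carbamates (s-BuLi, TMEDA, THF, −78 °C), with TMSCl quench gives 4,6-dimethoxy-5-(methoxymethoxy)-2-(trimethylsilyl)-1,3-phenylene bis(diethylcarbamate) F6. LiAlH4 in THF removes both carbamates to give 9.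

Step 5. The O-to-C silyl shift may be incomplete, and the very electron-rich arylsilane 9 may lose silicon to a proton during work-up or on silica. The fallback avoids the free silyl resorcinol; it sets out from 8 in the flask and comes back at 10. Quenching 8 with Tf2O at −78 °C gives 4,6-dimethoxy-5-(methoxymethoxy)-2-(trimethylsilyl)-3-[(trimethylsilyl)oxy]phenyl trifluoromethanesulfonate F7. Buffered methanolysis of the silyl ether gives 3-hydroxy-4,6-dimethoxy-5-(methoxymethoxy)-2-(trimethylsilyl)phenyl trifluoromethanesulfonate F8, a less electron-rich arylsilane. A second triflation (Tf2O, pyridine) gives 10.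

Step 12. Hydroxide may add at C2 of the chromone, which the C5 triflate makes more electrophilic, and the opened diketone may suffer retro-Claisen cleavage. Ring opening alone would be harmless, because reclosure through either ortho oxygen of the symmetric ring A gives the same flavone. The fallback reverses the order of unmasking; it sets out from 20 and comes back at 22. HCl in methanol first removes the three MOM groups to give 2-(3,6-dihydroxy-2-methoxyphenyl)-7-hydroxy-6,8-dimethoxy-4-oxo-4H-chromen-5-yl trifluoromethanesulfonate F9. Et4NOH is then applied under argon with Na2S2O4 present. The C7 phenoxide that forms first donates into the pyranone and suppresses attack at C2, while the reductant protects the hydroquinone.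

## Further compounds

F1 | step 11 | 2-bromo-4,6-dimethoxy-1,3,5-tris(methoxymethoxy)benzene | COCOc1c(OC)c(OCOC)c(Br)c(OCOC)c1OC
F2 | step 11 | N-methoxy-3-[2-methoxy-3,6-bis(methoxymethoxy)phenyl]-N-methylprop-2-ynamide | CON(C)C(=O)C#Cc1c(OC)c(OCOC)ccc1OCOC
F3 | step 11 | 1-[3,5-dimethoxy-2,4,6-tris(methoxymethoxy)phenyl]-3-[2-methoxy-3,6-bis(methoxymethoxy)phenyl]prop-2-yn-1-one | COCOc1ccc(OCOC)c(OC)c1C#CC(=O)c1c(OCOC)c(OC)c(OCOC)c(OC)c1OCOC
F4 | step 11 | 3-(3,6-dihydroxy-2-methoxyphenyl)-1-(2,4,6-trihydroxy-3,5-dimethoxyphenyl)prop-2-yn-1-one | COc1c(O)ccc(O)c1C#CC(=O)c1c(O)c(OC)c(O)c(OC)c1O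
F0 | step 3 | none | none
F5 | step 4 | 4,6-dimethoxy-5-(methoxymethoxy)-1,3-phenylene bis(diethylcarbamate) | COCOc1c(OC)c(OC(=O)N(CC)CC)cc(OC(=O)N(CC)CC)c1OC
F6 | step 4 | 4,6-dimethoxy-5-(methoxymethoxy)-2-(trimethylsilyl)-1,3-phenylene bis(diethylcarbamate) | COCOc1c(OC)c(OC(=O)N(CC)CC)c([Si](C)(C)C)c(OC(=O)N(CC)CC)c1OC
F7 | step 5 | 4,6-dimethoxy-5-(methoxymethoxy)-2-(trimethylsilyl)-3-[(trimethylsilyl)oxy]phenyl trifluoromethanesulfonate | COCOc1c(OC)c(O[Si](C)(C)C)c([Si](C)(C)C)c(OS(=O)(=O)C(F)(F)F)c1OC
F8 | step 5 | 3-hydroxy-4,6-dimethoxy-5-(methoxymethoxy)-2-(trimethylsilyl)phenyl trifluoromethanesulfonate | COCOc1c(OC)c(O)c([Si](C)(C)C)c(OS(=O)(=O)C(F)(F)F)c1OC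
F9 | step 12 | 2-(3,6-dihydroxy-2-methoxyphenyl)-7-hydroxy-6,8-dimethoxy-4-oxo-4H-chromen-5-yl trifluoromethanesulfonate | COc1c(O)ccc(O)c1-c1cc(=O)c2c(OS(=O)(=O)C(F)(F)F)c(OC)c(O)c(OC)c2o1
A1 | alternative 1 | 7-tert-butoxy-5,8-dihydroxy-6-methoxy-2-[2-methoxy-3,6-bis(methoxymethoxy)phenyl]-4H-chromen-4-one | COCOc1ccc(OCOC)c(OC)c1-c1cc(=O)c2c(O)c(OC)c(OC(C)(C)C)c(O)c2o1
A2 | alternative 1 | 2-tert-butoxy-4-hydroxy-3-methoxy-4-{6-[2-methoxy-3,6-bis(methoxymethoxy)phenyl]-4-oxo-4H-pyran-3-yl}cyclobut-2-en-1-one (racemic) | COCOc1ccc(OCOC)c(OC)c1-c1cc(=O)c(C2(O)C(OC)=C(OC(C)(C)C)C2=O)co1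
A3 | alternative 1 | 3-tert-butoxy-4-methoxycyclobut-3-ene-1,2-dione | COC1=C(OC(C)(C)C)C(=O)C1=O
A4 | alternative 2 | 7-(benzyloxy)-2-[3,6-bis(benzyloxy)-2-methoxyphenyl]-5-hydroxy-6,8-dimethoxy-4H-chromen-4-one | COc1c(OCc2ccccc2)ccc(OCc2ccccc2)c1-c1cc(=O)c2c(O)c(OC)c(OCc3ccccc3)c(OC)c2o1
A5 | alternative 2 | 5-(benzyloxy)-4,6-dimethoxybenzene-1,3-diol | COc1c(O)cc(O)c(OC)c1OCc1ccccc1
A6 | alternative 2 | ethyl 3-[3,6-bis(benzyloxy)-2-methoxyphenyl]-3-oxopropanoate | CCOC(=O)CC(=O)c1c(OC)c(OCc2ccccc2)ccc1OCc1ccccc1
A7 | alternative 3 | 7-(benzyloxy)-5-bromo-6,8-dimethoxy-2-[2-methoxy-3,6-bis(methoxymethoxy)phenyl]-4H-chromen-4-one | COCOc1ccc(OCOC)c(OC)c1-c1cc(=O)c2c(Br)c(OC)c(OCc3ccccc3)c(OC)c2o1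
A8 | alternative 3 | 1-[4-(benzyloxy)-2,6-dibromo-3,5-dimethoxyphenyl]-3-[2-methoxy-3,6-bis(methoxymethoxy)phenyl]propane-1,3-dione | O=C(CC(=O)c1c(OC)c(OCOC)ccc1OCOC)c1c(Br)c(OC)c(OCc2ccccc2)c(OC)c1Br
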